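**Retrosynthetic overview**
1. Target 21 ⇐ 20 ⇐ 19: final desilylation and 1,2-reduction of a C4 formyl group.
2. 19 ⇐ 18 ⇐ 17: cyclopentane and dihydropyran close together in one intramolecular inverse-demand hetero-Diels–Alder reaction of an alkylidene malondialdehyde with an (E)-enol ester that already carries the C1 acyl group. No ring exists before this step.
3. 17 ⇐ 15 + 16 (copper C–O coupling of a vinyl iodide); 15 ⇐ 13 + 14 (cross-metathesis).
4. 13 ⇐ 11 ⇐ 7 + 10: C7/C8 diol with the coumarate on C10, from a Sharpless epoxide opened at C8 by its own ester carbonyl (inversion).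
5. 7 ⇐ 6 ⇐ 4 + 5 ⇐ 3 ⇐ 1 + 2: dienol by trans-hydrostannation and Stille coupling.

Assumption: iridoid numbering (C1, C3–C11) is used for carbon atoms throughout; (3S)-3-methylpentanoic acid, (E)-1,2-diiodoethene and 2-methylidenepropane-1,3-diol are taken as purchasable.

**Step 1**
Reactants: 1 prop-2-yn-1-ol; 2 3-bromoprop-1-ene
Product: 3 hex-5-en-2-yn-1-ol
Conditions: CuI (10 mol%), K2CO3, Bu4NI (cat.), DMF, 23 °C
Reagents that add atoms: none
Why: Copper-catalysed propargyl–allyl coupling (SN2 alkylation of the copper acetylide) joins C6 to C7 and leaves the free alcohol untouched.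

**Step 2**
Reactants: 3 hex-5-en-2-yn-1-ol
Product: 4 (2Z)-2-(tributylstannyl)hexa-2,5-dien-1-ol
Conditions: Bu3SnH (1.1 equiv), [Cp*RuCl]4 (1.25 mol%), CH2Cl2, 23 °C
Reagents that add atoms: tributyltin hydride CCCC[SnH](CCCC)CCCC
Why: Hydroxyl-directed ruthenium-catalysed trans-hydrostannation puts tin on the carbon next to CH2OH and hydrogen trans to it, so the allyl chain ends up cis to tin.

**Step 3**
Reactants: 4 (2Z)-2-(tributylstannyl)hexa-2,5-dien-1-ol; 5 (E)-1,2-diiodoethene (3 equiv)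
Product: 6 (2E)-2-[(E)-2-iodoethenyl]hexa-2,5-dien-1-ol
Conditions: Pd2(dba)3 (2.5 mol%), AsPh3 (10 mol%), CuI (10 mol%), NMP, 23 °C, dark
Reagents that add atoms: none
Why: Stille coupling proceeds with retention at both partners, and the excess diiodide keeps it to mono-coupling, giving the (E)-vinyl iodide that becomes C9=C1 cis to the C6 chain.

**Step 4**
Reactants: 6 (2E)-2-[(E)-2-iodoethenyl]hexa-2,5-dien-1-ol
Product: 7 [(2S,3S)-2-[(E)-2-iodoethenyl]-3-(prop-2-en-1-yl)oxiran-2-yl]methanol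
Conditions: Ti(OiPr)4 (10 mol%), L-(+)-diethyl tartrate (12 mol%), t-BuOOH, 4 Å MS, CH2Cl2, −20 °C
Reagents that add atoms: tert-butyl hydroperoxide CC(C)(C)OO
Why: Sharpless asymmetric epoxidation touches only the allylic-alcohol alkene, and L-(+)-tartrate gives the (2S,3S)-epoxide, which fixes C7 in its final configuration and C8 in the configuration that is inverted in step 7.

**Step 5**
Reactants: 8 (2E)-3-(4-hydroxyphenyl)prop-2-enoic acid
Product: 10 (2E)-3-{4-[(triisopropylsilyl)oxy]phenyl}prop-2-enoic acid, via bis-silyl ester 9 (not isolated)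
Conditions: iPr3SiCl (2.2 equiv), imidazole, DMF, 23 °C; then AcOH/THF/H2O, 23 °C
Reagents that add atoms: triisopropylsilyl chloride CC(C)[Si](Cl)(C(C)C)C(C)C
Why: Bis-silylation followed by selective hydrolysis of the labile silyl ester masks only the phenol (silyl protection).

**Step 6**
Reactants: 7 [(2S,3S)-2-[(E)-2-iodoethenyl]-3-(prop-2-en-1-yl)oxiran-2-yl]methanol; 10 (2E)-3-{4-[(triisopropylsilyl)oxy]phenyl}prop-2-enoic acid
Product: 11 [(2S,3S)-2-[(E)-2-iodoethenyl]-3-(prop-2-en-1-yl)oxiran-2-yl]methyl (2E)-3-{4-[(triisopropylsilyl)oxy]phenyl}prop-2-enoate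
Conditions: DCC, DMAP (cat.), CH2Cl2, 0 → 23 °C
Reagents that add atoms: none
Why: Steglich esterification places the cinnamate on C10, the only hydroxyl present, where it also serves as the internal nucleophile for step 7.

**Step 7**
Reactants: 11 [(2S,3S)-2-[(E)-2-iodoethenyl]-3-(prop-2-en-1-yl)oxiran-2-yl]methyl (2E)-3-{4-[(triisopropylsilyl)oxy]phenyl}prop-2-enoate
Product: 13 (2R,3S)-2-hydroxy-2-[(E)-2-iodoethenyl]-3-[(triethylsilyl)oxy]hex-5-en-1-yl (2E)-3-{4-[(triisopropylsilyl)oxy]phenyl}prop-2-enoate, via dioxolanylium triflate 12 (not isolated)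
Conditions: Et3SiOTf (1.1 equiv), CH2Cl2, −78 °C; then aq NaHCO3/THF, 0 → 23 °C
Reagents that add atoms: triethylsilyl trifluoromethanesulfonate CC[Si](CC)(CC)OS(=O)(=O)C(F)(F)F; water O
Why: Proposed new method: the silyl triflate silylates the epoxide oxygen and the C10 ester carbonyl opens the activated epoxide from the back at the tertiary allylic C8 (five-membered acyloxonium, inversion at C8, C7 kept as its triethylsilyl ether), after which water opens the dioxolanylium ion and the acyl group settles on the primary oxygen; the closest known chemistry is the Lewis-acid epoxy-ester to ortho-ester rearrangement and acetoxonium neighbouring-group participation.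

**Step 8**
Reactants: 13 (2R,3S)-2-hydroxy-2-[(E)-2-iodoethenyl]-3-[(triethylsilyl)oxy]hex-5-en-1-yl (2E)-3-{4-[(triisopropylsilyl)oxy]phenyl}prop-2-enoate; 14 2-methylidenepropane-1,3-diol (5 equiv)
Product: 15 (2R,3S)-2,7-dihydroxy-6-(hydroxymethyl)-2-[(E)-2-iodoethenyl]-3-[(triethylsilyl)oxy]hept-5-en-1-yl (2E)-3-{4-[(triisopropylsilyl)oxy]phenyl}prop-2-enoate
Conditions: Hoveyda–Grubbs second-generation catalyst (5 mol%), 1,4-benzoquinone (10 mol%), CH2Cl2, 40 °C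
Reagents that add atoms: none
Why: Olefin cross-metathesis of the terminal alkene with a symmetrical 1,1-disubstituted partner raises no E/Z question, and the hindered vinyl iodide and the cinnamate alkene are inert to the catalyst.

**Step 9**
Reactants: 15 (2R,3S)-2,7-dihydroxy-6-(hydroxymethyl)-2-[(E)-2-iodoethenyl]-3-[(triethylsilyl)oxy]hept-5-en-1-yl (2E)-3-{4-[(triisopropylsilyl)oxy]phenyl}prop-2-enoate; 16 (3S)-3-methylpentanoic acid (1.5 equiv)
Product: 17 (1E,3R,4S)-3,8-dihydroxy-7-(hydroxymethyl)-4-[(triethylsilyl)oxy]-3-({[(2E)-3-{4-[(triisopropylsilyl)oxy]phenyl}prop-2-enoyl]oxy}methyl)octa-1,6-dien-1-yl (3S)-3-methylpentanoate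
Conditions: Cs2CO3 (0.75 equiv), CuI (10 mol%), 3,4,7,8-tetramethyl-1,10-phenanthroline (20 mol%), 4 Å MS, PhMe, 70 °C
Reagents that add atoms: none
Why: Ullmann-type copper-catalysed O-vinylation of the caesium carboxylate goes with retention to the (E)-enol ester, and because no base is left over the free alcohols are not deprotonated and do not compete.

**Step 10**
Reactants: 17 (1E,3R,4S)-3,8-dihydroxy-7-(hydroxymethyl)-4-[(triethylsilyl)oxy]-3-({[(2E)-3-{4-[(triisopropylsilyl)oxy]phenyl}prop-2-enoyl]oxy}methyl)octa-1,6-dien-1-yl (3S)-3-methylpentanoate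
Product: 19 (1S,4aS,6S,7R,7aS)-4-formyl-7-hydroxy-6-[(triethylsilyl)oxy]-7-({[(2E)-3-{4-[(triisopropylsilyl)oxy]phenyl}prop-2-enoyl]oxy}methyl)-1,4a,5,6,7,7a-hexahydrocyclopenta[c]pyran-1-yl (3S)-3-methylpentanoate, via alkylidene malondialdehyde 18 (not isolated)
Conditions: MnO2 (excess), CH2Cl2, 23 °C; filter; PhMe, 50 °C
Reagents that add atoms: none
Why: Proposed new method: MnO2 oxidises only the two primary allylic alcohols to an alkylidene malondialdehyde, whose formyl group trans to the chain acts as an electron-poor 1-oxadiene in an intramolecular inverse-electron-demand hetero-Diels–Alder reaction with the (E)-enol ester, closing the cyclopentane (C5–C9) and the dihydropyran (O2–C1) together; the three-atom tether enforces cis fusion, suprafacial addition to the E-enol ester puts the C1 acyloxy group cis to H9 (1S), and the C7 silyl ether and the C8 CH2O-acyl group take the convex face while the small tertiary OH sits inside (4aS, 7aS); the closest known chemistry is the Tietze-type intramolecular hetero-Diels–Alder reaction of alkylidene-1,3-dicarbonyls and the enamine–enal cycloaddition used for iridoids.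

**Step 11**
Reactants: 19 (1S,4aS,6S,7R,7aS)-4-formyl-7-hydroxy-6-[(triethylsilyl)oxy]-7-({[(2E)-3-{4-[(triisopropylsilyl)oxy]phenyl}prop-2-enoyl]oxy}methyl)-1,4a,5,6,7,7a-hexahydrocyclopenta[c]pyran-1-yl (3S)-3-methylpentanoate
Product: 20 (1S,4aS,6S,7R,7aS)-7-hydroxy-4-(hydroxymethyl)-6-[(triethylsilyl)oxy]-7-({[(2E)-3-{4-[(triisopropylsilyl)oxy]phenyl}prop-2-enoyl]oxy}methyl)-1,4a,5,6,7,7a-hexahydrocyclopenta[c]pyran-1-yl (3S)-3-methylpentanoate
Conditions: NaBH4, CeCl3·7H2O, MeOH/THF, −78 °C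
Reagents that add atoms: none
Why: Luche 1,2-reduction takes the vinylogous formate aldehyde to the C11 alcohol, while the esters, the C1 acylal and the silyl ethers are inert at this temperature.

**Step 12**
Reactants: 20 (1S,4aS,6S,7R,7aS)-7-hydroxy-4-(hydroxymethyl)-6-[(triethylsilyl)oxy]-7-({[(2E)-3-{4-[(triisopropylsilyl)oxy]phenyl}prop-2-enoyl]oxy}methyl)-1,4a,5,6,7,7a-hexahydrocyclopenta[c]pyran-1-yl (3S)-3-methylpentanoate
Product: 21 (1S,4aS,6S,7R,7aS)-6,7-dihydroxy-4-(hydroxymethyl)-7-({[(2E)-3-(4-hydroxyphenyl)prop-2-enoyl]oxy}methyl)-1,4a,5,6,7,7a-hexahydrocyclopenta[c]pyran-1-yl (3S)-3-methylpentanoate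
Conditions: Bu4NF/AcOH (1:1, 2.5 equiv), THF, 0 → 23 °C
Reagents that add atoms: none
Why: Buffered fluoride desilylation removes the secondary triethylsilyl ether and the aryl triisopropylsilyl ether without cleaving the acylal or moving acyl groups.

**Compound list**
1 | prop-2-yn-1-ol | C#CCO | starting material
2 | 3-bromoprop-1-ene | C=CCBr | starting material
3 | hex-5-en-2-yn-1-ol | OCC#CCC=C | intermediate
4 | (2Z)-2-(tributylstannyl)hexa-2,5-dien-1-ol | C=CC/C=C(/CO)\[Sn](CCCC)(CCCC)CCCC | intermediate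
5 | (E)-1,2-diiodoethene | I/C=C/I | starting material
6 | (2E)-2-[(E)-2-iodoethenyl]hexa-2,5-dien-1-ol | C=CC/C=C(/CO)\C=C\I | intermediate
7 | [(2S,3S)-2-[(E)-2-iodoethenyl]-3-(prop-2-en-1-yl)oxiran-2-yl]methanol | C=CC[C@@H]1O[C@]1(CO)/C=C/I | intermediate
8 | (2E)-3-(4-hydroxyphenyl)prop-2-enoic acid (p-coumaric acid) | OC(=O)/C=C/c1ccc(O)cc1 | starting material
9 | triisopropylsilyl (2E)-3-{4-[(triisopropylsilyl)oxy]phenyl}prop-2-enoate | CC(C)[Si](OC(=O)/C=C/c1ccc(O[Si](C(C)C)(C(C)C)C(C)C)cc1)(C(C)C)C(C)C | intermediate (not isolated)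
10 | (2E)-3-{4-[(triisopropylsilyl)oxy]phenyl}prop-2-enoic acid | OC(=O)/C=C/c1ccc(O[Si](C(C)C)(C(C)C)C(C)C)cc1 | intermediate
11 | [(2S,3S)-2-[(E)-2-iodoethenyl]-3-(prop-2-en-1-yl)oxiran-2-yl]methyl (2E)-3-{4-[(triisopropylsilyl)oxy]phenyl}prop-2-enoate | C=CC[C@@H]1O[C@]1(COC(=O)/C=C/c2ccc(O[Si](C(C)C)(C(C)C)C(C)C)cc2)/C=C/I | intermediate
12 | (4R)-4-[(E)-2-iodoethenyl]-4-{(1S)-1-[(triethylsilyl)oxy]but-3-en-1-yl}-2-[(E)-2-{4-[(triisopropylsilyl)oxy]phenyl}ethenyl]-1,3-dioxolan-2-ylium trifluoromethanesulfonate | C=CC[C@H](O[Si](CC)(CC)CC)[C@@]1(/C=C/I)COC(/C=C/c2ccc(O[Si](C(C)C)(C(C)C)C(C)C)cc2)=[O+]1.[O-]S(=O)(=O)C(F)(F)F | intermediate (not isolated)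
13 | (2R,3S)-2-hydroxy-2-[(E)-2-iodoethenyl]-3-[(triethylsilyl)oxy]hex-5-en-1-yl (2E)-3-{4-[(triisopropylsilyl)oxy]phenyl}prop-2-enoate | C=CC[C@H](O[Si](CC)(CC)CC)[C@](O)(COC(=O)/C=C/c1ccc(O[Si](C(C)C)(C(C)C)C(C)C)cc1)/C=C/I | intermediate
14 | 2-methylidenepropane-1,3-diol | C=C(CO)CO | starting material
15 | (2R,3S)-2,7-dihydroxy-6-(hydroxymethyl)-2-[(E)-2-iodoethenyl]-3-[(triethylsilyl)oxy]hept-5-en-1-yl (2E)-3-{4-[(triisopropylsilyl)oxy]phenyl}prop-2-enoate | OCC(CO)=CC[C@H](O[Si](CC)(CC)CC)[C@](O)(COC(=O)/C=C/c1ccc(O[Si](C(C)C)(C(C)C)C(C)C)cc1)/C=C/I | intermediate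
16 | (3S)-3-methylpentanoic acid | CC[C@H](C)CC(=O)O | starting material
17 | (1E,3R,4S)-3,8-dihydroxy-7-(hydroxymethyl)-4-[(triethylsilyl)oxy]-3-({[(2E)-3-{4-[(triisopropylsilyl)oxy]phenyl}prop-2-enoyl]oxy}methyl)octa-1,6-dien-1-yl (3S)-3-methylpentanoate | OCC(CO)=CC[C@H](O[Si](CC)(CC)CC)[C@](O)(COC(=O)/C=C/c1ccc(O[Si](C(C)C)(C(C)C)C(C)C)cc1)/C=C/OC(=O)C[C@@H](C)CC | intermediate
18 | (1E,3R,4S)-7-formyl-3-hydroxy-8-oxo-4-[(triethylsilyl)oxy]-3-({[(2E)-3-{4-[(triisopropylsilyl)oxy]phenyl}prop-2-enoyl]oxy}methyl)octa-1,6-dien-1-yl (3S)-3-methylpentanoate | O=CC(C=O)=CC[C@H](O[Si](CC)(CC)CC)[C@](O)(COC(=O)/C=C/c1ccc(O[Si](C(C)C)(C(C)C)C(C)C)cc1)/C=C/OC(=O)C[C@@H](C)CC | intermediate (not isolated)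
19 | (1S,4aS,6S,7R,7aS)-4-formyl-7-hydroxy-6-[(triethylsilyl)oxy]-7-({[(2E)-3-{4-[(triisopropylsilyl)oxy]phenyl}prop-2-enoyl]oxy}methyl)-1,4a,5,6,7,7a-hexahydrocyclopenta[c]pyran-1-yl (3S)-3-methylpentanoate | CC[C@H](C)CC(=O)O[C@@H]1OC=C(C=O)[C@H]2C[C@H](O[Si](CC)(CC)CC)[C@](O)(COC(=O)/C=C/c3ccc(O[Si](C(C)C)(C(C)C)C(C)C)cc3)[C@@H]12 | intermediate
20 | (1S,4aS,6S,7R,7aS)-7-hydroxy-4-(hydroxymethyl)-6-[(triethylsilyl)oxy]-7-({[(2E)-3-{4-[(triisopropylsilyl)oxy]phenyl}prop-2-enoyl]oxy}methyl)-1,4a,5,6,7,7a-hexahydrocyclopenta[c]pyran-1-yl (3S)-3-methylpentanoate | CC[C@H](C)CC(=O)O[C@@H]1OC=C(CO)[C@H]2C[C@H](O[Si](CC)(CC)CC)[C@](O)(COC(=O)/C=C/c3ccc(O[Si](C(C)C)(C(C)C)C(C)C)cc3)[C@@H]12 | intermediate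
21 | (1S,4aS,6S,7R,7aS)-6,7-dihydroxy-4-(hydroxymethyl)-7-({[(2E)-3-(4-hydroxyphenyl)prop-2-enoyl]oxy}methyl)-1,4a,5,6,7,7a-hexahydrocyclopenta[c]pyran-1-yl (3S)-3-methylpentanoate | CC[C@H](C)CC(=O)O[C@@H]1OC=C(CO)[C@H]2C[C@H](O)[C@](O)(COC(=O)/C=C/c3ccc(O)cc3)[C@@H]12 | target

**Totals**
Total step count: 12. Longest linear sequence: 11 steps (steps 1–4 and 6–12, from prop-2-yn-1-ol); step 5 is a one-step branch.

**Steps most likely to fail, with fallbacks**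

Step 7 (epoxide opening at the tertiary allylic C8; ionisation could erode the inversion). The fallback avoids breaking the C8–O bond and sets out from 6. Sharpless epoxidation with D-(−)-diethyl tartrate gives the enantiomeric epoxy alcohol [(2R,3R)-2-[(E)-2-iodoethenyl]-3-(prop-2-en-1-yl)oxiran-2-yl]methanol F1. Ti(OiPr)4-mediated opening of F1 with acid 10 at the secondary carbon (C7, inversion, C8 retained) gives the C7 ester (2R,3S)-1,2-dihydroxy-2-[(E)-2-iodoethenyl]hex-5-en-3-yl (2E)-3-{4-[(triisopropylsilyl)oxy]phenyl}prop-2-enoate F2. Base-catalysed (DBU) 1,3-acyl migration to the primary oxygen gives (2R,3S)-2,3-dihydroxy-2-[(E)-2-iodoethenyl]hex-5-en-1-yl (2E)-3-{4-[(triisopropylsilyl)oxy]phenyl}prop-2-enoate F3. Selective silylation of the secondary hydroxyl (Et3SiOTf, 2,6-lutidine, −78 °C) comes back to the route at 13.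

Step 9 (copper O-vinylation of the carboxylate in the presence of four hydroxyl groups). The fallback switches from the Ullmann manifold to an oxidative boron coupling and sets out from 15. Miyaura borylation (PdCl2(PPh3)2, B2pin2, KOPh, PhMe, 50 °C) gives the alkenyl boronate (2R,3S)-2,7-dihydroxy-6-(hydroxymethyl)-2-[(E)-2-(4,4,5,5-tetramethyl-1,3,2-dioxaborolan-2-yl)ethenyl]-3-[(triethylsilyl)oxy]hept-5-en-1-yl (2E)-3-{4-[(triisopropylsilyl)oxy]phenyl}prop-2-enoate F4. Chan–Lam-type oxidative coupling of F4 with acid 16 (Cu(OAc)2, DMAP, O2, 4 Å MS) proceeds with retention and comes back to the route at 17.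

Step 10 (the double ring closure; the enol ester may be too poor a dienophile or the facial selectivity too low). The fallback replaces the enol ester by an enamine and installs the C1 ester afterwards; it sets out from 17.
- Mild methanolysis of the enol ester (K2CO3 cat., MeOH, −20 °C) frees the aldehyde (2R,3S)-2,7-dihydroxy-6-(hydroxymethyl)-2-(2-oxoethyl)-3-[(triethylsilyl)oxy]hept-5-en-1-yl (2E)-3-{4-[(triisopropylsilyl)oxy]phenyl}prop-2-enoate F5.
- MnO2 gives the trialdehyde (2R,3S)-6-formyl-2-hydroxy-7-oxo-2-(2-oxoethyl)-3-[(triethylsilyl)oxy]hept-5-en-1-yl (2E)-3-{4-[(triisopropylsilyl)oxy]phenyl}prop-2-enoate F6.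
- N-Methylaniline condenses with the saturated aldehyde to the enamine (2R,3S)-6-formyl-2-hydroxy-2-{(E)-2-[methyl(phenyl)amino]ethenyl}-7-oxo-3-[(triethylsilyl)oxy]hept-5-en-1-yl (2E)-3-{4-[(triisopropylsilyl)oxy]phenyl}prop-2-enoate F7.
- F7 undergoes the enamine–enal cycloaddition at 23 °C to the N,O-acetal [(1R,4aS,6S,7R,7aS)-4-formyl-7-hydroxy-1-[methyl(phenyl)amino]-6-[(triethylsilyl)oxy]-1,4a,5,6,7,7a-hexahydrocyclopenta[c]pyran-7-yl]methyl (2E)-3-{4-[(triisopropylsilyl)oxy]phenyl}prop-2-enoate F8.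
- Wet silica hydrolyses F8 to the lactol [(1R,4aS,6S,7R,7aS)-4-formyl-1,7-dihydroxy-6-[(triethylsilyl)oxy]-1,4a,5,6,7,7a-hexahydrocyclopenta[c]pyran-7-yl]methyl (2E)-3-{4-[(triisopropylsilyl)oxy]phenyl}prop-2-enoate F9.
- Acylation of F9 with acid 16 (DCC, DMAP) under anomeric control comes back to the route at 19.

**Further compounds**
F1 | step 7 | [(2R,3R)-2-[(E)-2-iodoethenyl]-3-(prop-2-en-1-yl)oxiran-2-yl]methanol | C=CC[C@H]1O[C@@]1(CO)/C=C/I
F2 | step 7 | (2R,3S)-1,2-dihydroxy-2-[(E)-2-iodoethenyl]hex-5-en-3-yl (2E)-3-{4-[(triisopropylsilyl)oxy]phenyl}prop-2-enoate | C=CC[C@H](OC(=O)/C=C/c1ccc(O[Si](C(C)C)(C(C)C)C(C)C)cc1)[C@](O)(CO)/C=C/I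
F3 | step 7 | (2R,3S)-2,3-dihydroxy-2-[(E)-2-iodoethenyl]hex-5-en-1-yl (2E)-3-{4-[(triisopropylsilyl)oxy]phenyl}prop-2-enoate | C=CC[C@H](O)[C@](O)(COC(=O)/C=C/c1ccc(O[Si](C(C)C)(C(C)C)C(C)C)cc1)/C=C/I
F4 | step 9 | (2R,3S)-2,7-dihydroxy-6-(hydroxymethyl)-2-[(E)-2-(4,4,5,5-tetramethyl-1,3,2-dioxaborolan-2-yl)ethenyl]-3-[(triethylsilyl)oxy]hept-5-en-1-yl (2E)-3-{4-[(triisopropylsilyl)oxy]phenyl}prop-2-enoate | OCC(CO)=CC[C@H](O[Si](CC)(CC)CC)[C@](O)(COC(=O)/C=C/c1ccc(O[Si](C(C)C)(C(C)C)C(C)C)cc1)/C=C/B1OC(C)(C)C(C)(C)O1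
F5 | step 10 | (2R,3S)-2,7-dihydroxy-6-(hydroxymethyl)-2-(2-oxoethyl)-3-[(triethylsilyl)oxy]hept-5-en-1-yl (2E)-3-{4-[(triisopropylsilyl)oxy]phenyl}prop-2-enoate | OCC(CO)=CC[C@H](O[Si](CC)(CC)CC)[C@](O)(COC(=O)/C=C/c1ccc(O[Si](C(C)C)(C(C)C)C(C)C)cc1)CC=O
F6 | step 10 | (2R,3S)-6-formyl-2-hydroxy-7-oxo-2-(2-oxoethyl)-3-[(triethylsilyl)oxy]hept-5-en-1-yl (2E)-3-{4-[(triisopropylsilyl)oxy]phenyl}prop-2-enoate | O=CC(C=O)=CC[C@H](O[Si](CC)(CC)CC)[C@](O)(COC(=O)/C=C/c1ccc(O[Si](C(C)C)(C(C)C)C(C)C)cc1)CC=O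
F7 | step 10 | (2R,3S)-6-formyl-2-hydroxy-2-{(E)-2-[methyl(phenyl)amino]ethenyl}-7-oxo-3-[(triethylsilyl)oxy]hept-5-en-1-yl (2E)-3-{4-[(triisopropylsilyl)oxy]phenyl}prop-2-enoate | O=CC(C=O)=CC[C@H](O[Si](CC)(CC)CC)[C@](O)(COC(=O)/C=C/c1ccc(O[Si](C(C)C)(C(C)C)C(C)C)cc1)/C=C/N(C)c1ccccc1
F8 | step 10 | [(1R,4aS,6S,7R,7aS)-4-formyl-7-hydroxy-1-[methyl(phenyl)amino]-6-[(triethylsilyl)oxy]-1,4a,5,6,7,7a-hexahydrocyclopenta[c]pyran-7-yl]methyl (2E)-3-{4-[(triisopropylsilyl)oxy]phenyl}prop-2-enoate | CN(c1ccccc1)[C@@H]1OC=C(C=O)[C@H]2C[C@H](O[Si](CC)(CC)CC)[C@](O)(COC(=O)/C=C/c3ccc(O[Si](C(C)C)(C(C)C)C(C)C)cc3)[C@@H]12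
F9 | step 10 | [(1R,4aS,6S,7R,7aS)-4-formyl-1,7-dihydroxy-6-[(triethylsilyl)oxy]-1,4a,5,6,7,7a-hexahydrocyclopenta[c]pyran-7-yl]methyl (2E)-3-{4-[(triisopropylsilyl)oxy]phenyl}prop-2-enoate | O[C@@H]1OC=C(C=O)[C@H]2C[C@H](O[Si](CC)(CC)CC)[C@](O)(COC(=O)/C=C/c3ccc(O[Si](C(C)C)(C(C)C)C(C)C)cc3)[C@@H]12
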